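**Retrosynthetic overview**
1. Both benzene rings are bought intact, so no ring is formed anywhere in the route.
2. Aryl–C(=O) bond: 2,6-dimethoxyphenyllithium (ortho-lithiation of 1,3-dimethoxybenzene) plus a Weinreb amide; the phenol is carried as a THP ether that falls off in the acidic work-up.
3. C9–aryl sp3–sp2 bond: B-alkyl Suzuki–Miyaura coupling of the 9-BBN adduct of N-methoxy-N-methylnon-8-enamide with commercial 2-(4-bromophenoxy)tetrahydro-2H-pyran.
4. Amide bond: non-8-enoic acid plus N,O-dimethylhydroxylamine hydrochloride.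
5. Forward order: amide formation, then C–C coupling, then ketone formation with concurrent deprotection (3 steps).

Assumption: the target has no stereocentre and is achiral, so there is no enantiomer to select; the only stereocentre in the route is the racemic THP acetal carbon (compounds 5, 7, 10, 11), which is removed in the last step.

**Step 1**
Reactants: 1 non-8-enoic acid; 2 N,O-dimethylhydroxylamine hydrochloride
Product: 4 N-methoxy-N-methylnon-8-enamide, via acyl imidazolide 3 (not isolated)
Conditions: CDI (1.1 equiv), CH2Cl2, rt, 1 h; then 2 (1.2 equiv), rt, 12 h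
Reagents that add atoms: N,O-dimethylhydroxylamine hydrochloride (compound 2), CNOC.Cl
Why: CDI amide coupling (nucleophilic acyl substitution), in which the acid is activated as acyl imidazolide 3 with loss of CO2 and the hydroxylamine, freed from its hydrochloride by the released imidazole, displaces imidazole to give the Weinreb amide; no stereocentre is involved.

**Step 2**
Reactants: 4 N-methoxy-N-methylnon-8-enamide; 5 2-(4-bromophenoxy)tetrahydro-2H-pyran
Product: 7 N-methoxy-N-methyl-9-[4-(tetrahydro-2H-pyran-2-yloxy)phenyl]nonanamide, via B-alkyl-9-BBN adduct 6 (not isolated)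
Conditions: 4 (1.2 equiv), 9-BBN (0.5 M in THF, 1.3 equiv), 0 °C → rt, 4 h; then 5 (1.0 equiv), PdCl2(dppf) (3 mol %), 3 M aq K3PO4 (3 equiv), DMF, 60 °C, 12 h
Reagents that add atoms: 2-(4-bromophenoxy)tetrahydro-2H-pyran (compound 5), Brc1ccc(OC2CCCCO2)cc1
Why: Anti-Markovnikov hydroboration of the terminal alkene by 9-BBN puts boron on C9, and the B-alkyl Suzuki–Miyaura coupling (oxidative addition of the aryl bromide to zerovalent palladium formed from PdCl2(dppf), phosphate-assisted transmetalation, reductive elimination outrunning β-hydride elimination with the dppf ligand) forms the C9–aryl bond while the Weinreb amide and the base-stable THP acetal are untouched; no stereocentre is set.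

**Step 3**
Reactants: 7 N-methoxy-N-methyl-9-[4-(tetrahydro-2H-pyran-2-yloxy)phenyl]nonanamide; 8 1,3-dimethoxybenzene
Product: 12 1-(2,6-dimethoxyphenyl)-9-(4-hydroxyphenyl)nonan-1-one, via 2,6-dimethoxyphenyllithium 9 (not isolated), via lithium hemiaminal adduct 10 (not isolated), via THP-protected ketone 11 (not isolated)
Conditions: 8 (2.2 equiv), n-BuLi (2.0 equiv), THF, 0 °C → rt, 2 h; then 7 (1.0 equiv), −78 → 0 °C, 2 h; then 2 M aq HCl, THF, rt, 3 h
Reagents that add atoms: 1,3-dimethoxybenzene (compound 8), COc1cccc(OC)c1
Why: Directed ortho-metalation of 8 at C2 between the two methoxy groups gives aryllithium 9, whose addition to the Weinreb amide stops at the chelated tetrahedral adduct 10 (Weinreb ketone synthesis, no over-addition), and aqueous HCl then collapses 10 to ketone 11 and hydrolyses the THP acetal to the free phenol; the product is achiral.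

**Compound list**
1 | non-8-enoic acid | C=CCCCCCCC(=O)O | starting material
2 | N,O-dimethylhydroxylamine hydrochloride | CNOC.Cl | starting material
3 | 1-(non-8-enoyl)imidazole (acyl imidazolide) | C=CCCCCCCC(=O)n1ccnc1 | intermediate
4 | N-methoxy-N-methylnon-8-enamide | C=CCCCCCCC(=O)N(C)OC | intermediate
5 | 2-(4-bromophenoxy)tetrahydro-2H-pyran (racemic) | Brc1ccc(OC2CCCCO2)cc1 | starting material
6 | 9-{9-[methoxy(methyl)amino]-9-oxononyl}-9-borabicyclo[3.3.1]nonane | CON(C)C(=O)CCCCCCCCB1C2CCCC1CCC2 | intermediate
7 | N-methoxy-N-methyl-9-[4-(tetrahydro-2H-pyran-2-yloxy)phenyl]nonanamide (racemic at the acetal carbon) | CON(C)C(=O)CCCCCCCCc1ccc(OC2CCCCO2)cc1 | intermediate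
8 | 1,3-dimethoxybenzene | COc1cccc(OC)c1 | starting material
9 | 2,6-dimethoxyphenyllithium | [Li]c1c(OC)cccc1OC | intermediate
10 | lithium 1-(2,6-dimethoxyphenyl)-1-[methoxy(methyl)amino]-9-[4-(tetrahydro-2H-pyran-2-yloxy)phenyl]nonan-1-olate (mixture of stereoisomers) | COc1cccc(OC)c1C(O[Li])(N(C)OC)CCCCCCCCc1ccc(OC2CCCCO2)cc1 | intermediate
11 | 1-(2,6-dimethoxyphenyl)-9-[4-(tetrahydro-2H-pyran-2-yloxy)phenyl]nonan-1-one (racemic at the acetal carbon) | COc1cccc(OC)c1C(=O)CCCCCCCCc1ccc(OC2CCCCO2)cc1 | intermediate
12 | 1-(2,6-dimethoxyphenyl)-9-(4-hydroxyphenyl)nonan-1-one | COc1cccc(OC)c1C(=O)CCCCCCCCc1ccc(O)cc1 | target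

**Step count**
Total steps: 3. Longest linear sequence: 3 steps (1 → 4 → 7 → 12).

**Steps most likely to fail, with fallbacks**

Step 3 (highest risk). The hindered, basic aryllithium may deprotonate the amide α-CH2 or strip the N-methoxy group instead of adding. The fallback sets out from 7 and uses an aldehyde addition followed by oxidation. i-Bu2AlH (THF, −78 °C) reduces the Weinreb amide to 9-[4-(tetrahydro-2H-pyran-2-yloxy)phenyl]nonanal F4. Aryllithium 9, made from 8 and n-BuLi as before, adds to this more electrophilic aldehyde at −78 °C to give racemic 1-(2,6-dimethoxyphenyl)-9-[4-(tetrahydro-2H-pyran-2-yloxy)phenyl]nonan-1-ol F5. Dess–Martin periodinane (NaHCO3, CH2Cl2, rt) oxidises the carbinol to ketone 11, where the fallback comes back to the route; the 2 M aq HCl treatment of step 3 then gives 12.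

Step 2. The B-alkyl coupling may suffer from protodeboronation, β-hydride elimination or incomplete hydroboration. The fallback sets out from 4, again with 5, and replaces the organoboron coupling by a Heck arylation and hydrogenation. Pd(OAc)2, P(o-tol)3, K2CO3, DMF at 110 °C gives (E)-N-methoxy-N-methyl-9-[4-(tetrahydro-2H-pyran-2-yloxy)phenyl]non-8-enamide F3, together with double-bond isomers that converge in the next operation. Hydrogenation (H2 1 atm, Pd/C, EtOAc with a trace of Et3N, rt) saturates the alkene and comes back to the route at 7. A minor branched regioisomer is removed by chromatography.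

Step 1 (lowest risk). The weakly nucleophilic hydroxylamine may attack the acyl imidazolide slowly. The fallback sets out from 1 and reverses the activation, so that the nitrogen partner is made the strong nucleophile. Fischer esterification (MeOH, cat. H2SO4, reflux) gives methyl non-8-enoate F1. Separately, 2 and i-PrMgCl (2 equiv per 2, THF, −20 °C) give chloromagnesium N-methoxy-N-methylamide F2, which attacks F1 at −20 → 0 °C and, after NH4Cl work-up, delivers 4, where the fallback comes back to the route.

**Further compounds**
F1 | step 1 | methyl non-8-enoate | C=CCCCCCCC(=O)OC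
F2 | step 1 | chloromagnesium N-methoxy-N-methylamide | CON(C)[Mg]Cl
F3 | step 2 | (E)-N-methoxy-N-methyl-9-[4-(tetrahydro-2H-pyran-2-yloxy)phenyl]non-8-enamide | CON(C)C(=O)CCCCCC/C=C/c1ccc(OC2CCCCO2)cc1
F4 | step 3 | 9-[4-(tetrahydro-2H-pyran-2-yloxy)phenyl]nonanal | O=CCCCCCCCCc1ccc(OC2CCCCO2)cc1
F5 | step 3 | 1-(2,6-dimethoxyphenyl)-9-[4-(tetrahydro-2H-pyran-2-yloxy)phenyl]nonan-1-ol | COc1cccc(OC)c1C(O)CCCCCCCCc1ccc(OC2CCCCO2)cc1
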